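**Plan**

1. Numbering: C1 = bridgehead next to C8 (CMe2); C2–C4 = enolised dione carbons with the aroyl group on C3; C5 = other bridgehead; C6 = CH2; C7 = geranyl-bearing CH; C9 = bridging C=O. Ring A = C1–C8–C7–C6–C5–C9, ring B = C1–C2–C3–C4–C5–C9.
2. Enabling feature: the C4 carbonyl, C3 and the aroyl carbonyl form a 1,3-dicarbonyl unit, the open form of an isoxazole whose C–C bond is C3–C4 and whose N–O bond stands for the two oxygens. C4 hangs on C5 and C2–C3 on C1, cis-1,3 across C9 on ring A.
3. Retrosynthetic cuts, in order: the isoxazole N–O and C4–N bonds (unmasking); C3–C4 and the aroyl C–O bond (nitrile oxide plus ynone); C1–C2 (aldol with an aryl propynal); C5–C4 (formaldehyde); C5–prenyl; C8–CH3; C1–prenyl; ring A into a geranylated aldehyde and methyl vinyl ketone.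
4. Forward order: ring A is made first by Michael/aldol annulation and substituted around its periphery; ring B and the isoxazole close together in the cycloaddition; N–O cleavage, hydrolysis and desilylation finish the synthesis.
5. Stereochemistry: C7 comes from the enamine-catalysed Michael addition; C5 and C1 are set by substrate control, the last substituent at each entering ring A anti to the geranyl group; the cycloaddition creates no stereocentre.

Key step: step 19

**Remarks before the steps**

- Atom labels C1–C9 in the Why lines follow the numbering of the plan; locants inside compound names follow nomenclature rules. Geranyl = (2E)-3,7-dimethylocta-2,6-dien-1-yl; prenyl = 3-methylbut-2-en-1-yl; Ar = 3,4-bis(tert-butyldimethylsilyloxy)phenyl.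
- Assumption: in step 3 the (S)-diarylprolinol ether shields the enamine face on the side of its diphenyl(methoxy)methyl group, as in related enamine Michael additions, so the (S)-catalyst leads to the (S)-adduct; were the sense opposite, the (R)-catalyst would be used.
- The target is treated as the enolised β-triketone drawn, one member of a set of rapidly interconverting tautomers.

**Route**

Step 1
Reactants: 1 geranyl bromide; 2 tert-butyl acetate
Product: 4 tert-butyl (4E)-5,9-dimethyldeca-4,8-dienoate, via lithium ester enolate 3 (not isolated)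
Conditions: LiN(i-Pr)2, THF, −78 °C; then 1, DMPU, −78 to 0 °C
Reagents that add atoms: none
Why: SN2 alkylation of a lithium ester enolate at the primary allylic bromide; an excess of enolate suppresses double alkylation and the trisubstituted alkenes are inert.

Step 2
Reactants: 4 tert-butyl (4E)-5,9-dimethyldeca-4,8-dienoate
Product: 5 (4E)-5,9-dimethyldeca-4,8-dienal
Conditions: i-Bu2AlH (1.05 equiv), CH2Cl2, −78 °C; then H2O work-up
Reagents that add atoms: none
Why: Partial hydride reduction of an ester; the tetrahedral aluminium alkoxide persists at −78 °C and releases the aldehyde only on work-up.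

Step 3
Reactants: 5 (4E)-5,9-dimethyldeca-4,8-dienal; 6 methyl vinyl ketone
Product: 8 (4S)-4-geranylcyclohex-2-en-1-one, via keto aldehyde 7 (not isolated)
Conditions: (S)-2-[methoxy(diphenyl)methyl]pyrrolidine (5 mol %), ethyl 3,4-dihydroxybenzoate (20 mol %), neat, 4 °C; then KOH (0.1 M aq.), n-Bu4NOH (cat.), Et2O–THF, reflux
Reagents that add atoms: none
Why: Enamine-catalysed Michael addition followed by base-induced intramolecular aldol condensation (a two-stage Robinson-type annulation); the E-enamine should be attacked on the face away from the diphenyl(methoxy)methyl group, which sets C7 as S in 7 and 8, and dilute biphasic base should close the ring faster than this centre epimerises.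

Step 4
Reactants: 8 (4S)-4-geranylcyclohex-2-en-1-one
Product: 9 {[(3S,4S)-4-geranyl-3-methylcyclohex-1-en-1-yl]oxy}trimethylsilane (3,4-trans)
Conditions: Me2CuLi (from MeLi and CuI), Me3SiCl, Et3N, THF, −78 °C
Reagents that add atoms: lithium dimethylcuprate, [Li+].C[Cu-]C (made from methyllithium, [Li]C, and CuI); chlorotrimethylsilane, C[Si](C)(C)Cl
Why: Silyl chloride-accelerated cuprate conjugate addition at C8, anti to the C7 geranyl group, with trapping of the enolate as its silyl enol ether; the new methyl-bearing centre is removed again in step 5.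

Step 5
Reactants: 9 {[(3S,4S)-4-geranyl-3-methylcyclohex-1-en-1-yl]oxy}trimethylsilane
Product: 10 (4S)-4-geranyl-3-methylcyclohex-2-en-1-one
Conditions: Pd(OAc)2 (10 mol %), O2 (1 atm), DMSO, 25 °C
Reagents that add atoms: none
Why: Saegusa–Ito oxidation; the palladium enolate formed from the silyl enol ether loses the C8 hydrogen by β-hydride elimination and oxygen reoxidises zerovalent palladium, while C7 is untouched.

Step 6
Reactants: 10 (4S)-4-geranyl-3-methylcyclohex-2-en-1-one
Product: 11 (4S)-4-geranyl-2-iodo-3-methylcyclohex-2-en-1-one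
Conditions: I2, pyridine, DMAP (cat.), CH2Cl2, 0 to 23 °C
Reagents that add atoms: iodine, II
Why: α-Iodination of an enone by reversible amine conjugate addition, iodination of the enolate at C1 and elimination (Baylis–Hillman-type addition–elimination), a process that tolerates isolated trisubstituted alkenes.

Step 7
Reactants: 11 (4S)-4-geranyl-2-iodo-3-methylcyclohex-2-en-1-one
Product: 12 (4S)-4-geranyl-3-methyl-2-prenylcyclohex-2-en-1-one
Conditions: tributyl(prenyl)stannane, Pd2(dba)3 (5 mol %), AsPh3, CuI (cat.), NMP, 60 °C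
Reagents that add atoms: tributyl(3-methylbut-2-en-1-yl)stannane, CCCC[Sn](CCCC)(CCCC)CC=C(C)C
Why: Stille cross-coupling of an α-iodoenone; reductive elimination from the allylpalladium intermediate should occur at the less substituted terminus and so give the linear prenyl group at C1.

Step 8
Reactants: 12 (4S)-4-geranyl-3-methyl-2-prenylcyclohex-2-en-1-one; 13 prenyl bromide
Product: 15 (4R)-4-geranyl-3-methyl-2,6-diprenylcyclohex-2-en-1-one (6-prenyl trans to geranyl; major epimer), via lithium dienolate 14 (not isolated)
Conditions: LiN(i-Pr)2, THF, −78 °C; then 13, −78 to −20 °C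
Reagents that add atoms: none
Why: Kinetic deprotonation at the C5 methylene gives the cross-conjugated dienolate, which is alkylated by the allylic bromide (enolate SN2 alkylation); the C5 configuration is of no consequence because step 9 re-enolises this carbon.

Step 9
Reactants: 15 (4R)-4-geranyl-3-methyl-2,6-diprenylcyclohex-2-en-1-one
Product: 17 (4R)-4-geranyl-6-(hydroxymethyl)-3-methyl-2,6-diprenylcyclohex-2-en-1-one (hydroxymethyl trans and 6-prenyl cis to geranyl), via lithium dienolate 16 (not isolated)
Conditions: LiN(i-Pr)2, THF, −78 to 0 °C; then CH2O (monomeric, THF), −78 °C; H2O quench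
Reagents that add atoms: formaldehyde, C=O
Why: Aldol addition of the fully substituted lithium enolate to formaldehyde; allylic 1,2-strain with the C8 methyl should hold the C7 geranyl group pseudoaxial, so the electrophile enters C5 anti to it and the C4 carbon ends trans to geranyl.

Step 10
Reactants: 17 (4R)-4-geranyl-6-(hydroxymethyl)-3-methyl-2,6-diprenylcyclohex-2-en-1-one
Product: 18 triethylsilyl ether of 17
Conditions: Et3SiCl, imidazole, DMF, 0 °C
Reagents that add atoms: chlorotriethylsilane, CC[Si](CC)(CC)Cl
Why: Silylation of the primary alcohol, which blocks retro-aldol loss of formaldehyde and keeps the C4 oxygen distinct from the one that arrives later at C2.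

Step 11
Reactants: 18 triethylsilyl ether of 17
Product: 19 trimethylsilyl enol ether of the ring A ketone (C9–O–Si; C1=C9 double bond; C8 gem-dimethyl)
Conditions: Me2CuLi (from MeLi and CuI), Me3SiCl, Et3N, THF–Et2O, −78 to 0 °C
Reagents that add atoms: lithium dimethylcuprate, [Li+].C[Cu-]C (made from methyllithium, [Li]C, and CuI); chlorotrimethylsilane, C[Si](C)(C)Cl
Why: Silyl chloride-accelerated cuprate conjugate addition to the tetrasubstituted enone builds the C8 gem-dimethyl group and stores the C1 enolate regiospecifically as its silyl enol ether.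

Step 12
Reactants: 20 3,4-dihydroxybenzaldehyde
Product: 21 3,4-bis(tert-butyldimethylsilyloxy)benzaldehyde
Conditions: t-BuMe2SiCl (2.5 equiv), imidazole, DMF, 23 °C
Reagents that add atoms: tert-butyldimethylsilyl chloride, CC(C)(C)[Si](C)(C)Cl
Why: Standard silylation of both phenols, which have to be masked against the oxidants of steps 17 and 19.

Step 13
Reactants: 21 3,4-bis(tert-butyldimethylsilyloxy)benzaldehyde
Product: 22 4-(2,2-dibromoethenyl)-1,2-bis(tert-butyldimethylsilyloxy)benzene
Conditions: CBr4, PPh3, Et3N, CH2Cl2, 0 °C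
Reagents that add atoms: carbon tetrabromide, BrC(Br)(Br)Br
Why: First stage of the Corey–Fuchs sequence, a Wittig-type olefination by the dibromomethylene ylide made from CBr4 and PPh3.

Step 14
Reactants: 22 4-(2,2-dibromoethenyl)-1,2-bis(tert-butyldimethylsilyloxy)benzene
Product: 24 3-[3,4-bis(tert-butyldimethylsilyloxy)phenyl]prop-2-ynal, via lithium acetylide 23 (not isolated)
Conditions: n-BuLi (2.1 equiv), THF, −78 °C; then DMF, −78 to 0 °C; inverse quench into cold pH 7 aqueous buffer
Reagents that add atoms: N,N-dimethylformamide, CN(C)C=O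
Why: Second stage of the Corey–Fuchs sequence: bromine–lithium exchange and rearrangement give the lithium acetylide, which is formylated by DMF; the buffered inverse quench keeps dimethylamine from adding to the ynal.

Step 15
Reactants: 19 trimethylsilyl enol ether of the ring A ketone; 24 3-[3,4-bis(tert-butyldimethylsilyloxy)phenyl]prop-2-ynal
Product: 26 ring A ketone with prenyl and a 1-hydroxy-3-arylprop-2-yn-1-yl group on C1 and prenyl and CH2OSiEt3 on C5 (C2 and C4 cis to each other and trans to geranyl; both carbinol epimers), via lithium enolate 25 (not isolated)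
Conditions: MeLi (1.0 equiv), THF, 0 °C; then 24, −78 °C; AcOH, −78 °C
Reagents that add atoms: none
Why: Regiospecific lithium enolate generation from the silyl enol ether and aldol addition to the unhindered, highly electrophilic ynal; axial attack on the half-chair with equatorial geranyl, anti to the axial C8 methyl, should place C2 cis to the C5 silyloxymethyl group and trans to geranyl, and the carbinol configuration is lost in step 17.

Step 16
Reactants: 26 aldol adduct
Product: 27 diol (C4 primary alcohol; C2 propargylic alcohol)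
Conditions: pyridinium p-toluenesulfonate, MeOH–CH2Cl2, 0 °C
Reagents that add atoms: none
Why: Acid-catalysed methanolysis removes the primary triethylsilyl ether selectively; aryl tert-butyldimethylsilyl ethers are stable to this weak acid.

Step 17
Reactants: 27 diol
Product: 28 ring A ketone with a formyl group on C5 and a 3-arylpropynoyl group on C1
Conditions: (COCl)2, DMSO, CH2Cl2, −78 to −40 °C; then Et3N, −78 to 0 °C
Reagents that add atoms: none
Why: Swern oxidation; both hydroxyls are first converted into alkoxysulfonium ions and are oxidised together when base is added, so no hydroxy aldehyde and hence no bridged lactol can form, and neither new carbonyl group has an enolisable α-carbon.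

Step 18
Reactants: 28 keto aldehyde ynone
Product: 29 (E)-aldoxime on C5 with the 3-arylpropynoyl group on C1
Conditions: NH2OH·HCl (1.1 equiv), NaOAc, MeOH–THF, 0 °C
Reagents that add atoms: hydroxylamine hydrochloride, NO.Cl
Why: Oxime condensation under acetate buffer, where acid-catalysed addition to the aldehyde is fast and most of the hydroxylamine is protonated, which should disfavour conjugate addition to the internal aryl ynone.

Step 19
Reactants: 29 (E)-aldoxime ynone
Product: 31 isoxazole-fused bicyclo[3.3.1]nonane-2,9-dione (masked bis-silyl oblongifolin B), via nitrile oxide 30 (not isolated)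
Conditions: PhI(OAc)2 (1.2 equiv), CF3CO2H (10 mol %), MeOH, 0 to 23 °C
Reagents that add atoms: none
Why: PhI(OAc)2 dehydrogenates the aldoxime to the nitrile oxide 30, whose carbon C4 and oxygen add in a concerted (3+2) cycloaddition across the ynone, C4 bonding to C3 and oxygen to the aryl-bearing carbon. The closest known reaction type is the intramolecular nitrile oxide–alkyne cycloaddition that gives ring-fused isoxazoles. Ring B closes through the new C3–C4 bond as a six-membered ring with the alkyne exo to it (6-exo-dig sense), and the isoxazole closes in the same concerted event. No stereocentre is created; C2 and C4 are already cis, and the dipole and the ynone meet 1,3-diaxially across C9 in the ring A chair that keeps geranyl equatorial. Regioselectivity is fixed by the tether, because the opposite orientation would need a seven-membered ring B; chemoselectivity over the alkenes follows because the C5 prenyl is tethered too closely, the C1 prenyl and C7 geranyl lie trans on ring A, and the conjugated ynone is the better dipolarophile. Dimerisation should be slow at the neopentyl-type C5, no enolate is formed so the non-enolisable 1,3-dicarbonyl units at C1 and C5 survive, and the silyl ethers keep the catechol safe from the oxidant.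

Step 20
Reactants: 31 isoxazole-fused dione
Product: 33 bis(tert-butyldimethylsilyl) oblongifolin B, via enaminone 32 (not isolated)
Conditions: Mo(CO)6 (1 equiv), MeCN–H2O (10:1), 80 °C; filtration; then 1 M HCl (aq.), THF, 23 to 40 °C
Reagents that add atoms: water, O
Why: Mo(CO)6-mediated reductive cleavage of the isoxazole N–O bond gives the primary enaminone (vinylogous amide) 32, which dilute acid should hydrolyse at C4 with loss of ammonia to the enolised triketone; alkenes and aryl silyl ethers tolerate both stages.

Step 21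
Reactants: 33 bis(tert-butyldimethylsilyl) oblongifolin B
Product: 34 oblongifolin B
Conditions: n-Bu4NF, AcOH (1:1), THF, 0 °C, argon
Reagents that add atoms: none
Why: Fluoride cleavage of the two aryl silyl ethers, buffered with acetic acid so that the acidic triketone and the catechol are not held as oxidation-prone anions.

**Compound list**

1 | geranyl bromide | CC(C)=CCC/C(C)=C/CBr | starting material
2 | tert-butyl acetate | CC(=O)OC(C)(C)C | starting material
3 | lithium enolate of tert-butyl acetate (not isolated) | C=C([O-])OC(C)(C)C.[Li+] | intermediate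
4 | tert-butyl (4E)-5,9-dimethyldeca-4,8-dienoate | CC(C)=CCC/C(C)=C/CCC(=O)OC(C)(C)C | intermediate
5 | (4E)-5,9-dimethyldeca-4,8-dienal | CC(C)=CCC/C(C)=C/CCC=O | intermediate
6 | methyl vinyl ketone | CC(=O)C=C | starting material
7 | (2S,4E)-5,9-dimethyl-2-(3-oxobutyl)deca-4,8-dienal (not isolated) | CC(C)=CCC/C(C)=C/C[C@@H](C=O)CCC(C)=O | intermediate
8 | (4S)-4-geranylcyclohex-2-en-1-one | CC(C)=CCC/C(C)=C/C[C@@H]1CCC(=O)C=C1 | intermediate
9 | {[(3S,4S)-4-geranyl-3-methylcyclohex-1-en-1-yl]oxy}trimethylsilane (3,4-trans) | CC(C)=CCC/C(C)=C/C[C@@H]1CCC(O[Si](C)(C)C)=C[C@H]1C | intermediate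
10 | (4S)-4-geranyl-3-methylcyclohex-2-en-1-one | CC(C)=CCC/C(C)=C/C[C@@H]1CCC(=O)C=C1C | intermediate
11 | (4S)-4-geranyl-2-iodo-3-methylcyclohex-2-en-1-one | CC(C)=CCC/C(C)=C/C[C@@H]1CCC(=O)C(I)=C1C | intermediate
12 | (4S)-4-geranyl-3-methyl-2-prenylcyclohex-2-en-1-one | CC(C)=CCC/C(C)=C/C[C@@H]1CCC(=O)C(CC=C(C)C)=C1C | intermediate
13 | prenyl bromide | CC(C)=CCBr | starting material
14 | lithium cross-conjugated dienolate of 12 (not isolated) | CC(C)=CCC/C(C)=C/C[C@@H]1CC=C([O-])C(CC=C(C)C)=C1C.[Li+] | intermediate
15 | (4R)-4-geranyl-3-methyl-2,6-diprenylcyclohex-2-en-1-one, 6-prenyl trans to geranyl (major epimer) | CC(C)=CCC/C(C)=C/C[C@@H]1C[C@@H](CC=C(C)C)C(=O)C(CC=C(C)C)=C1C | intermediate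
16 | lithium cross-conjugated dienolate of 15 (not isolated) | CC(C)=CCC/C(C)=C/C[C@@H]1CC(CC=C(C)C)=C([O-])C(CC=C(C)C)=C1C.[Li+] | intermediate
17 | (4R)-4-geranyl-6-(hydroxymethyl)-3-methyl-2,6-diprenylcyclohex-2-en-1-one, hydroxymethyl trans and 6-prenyl cis to geranyl | CC(C)=CCC/C(C)=C/C[C@@H]1C[C@](CO)(CC=C(C)C)C(=O)C(CC=C(C)C)=C1C | intermediate
18 | triethylsilyl ether of 17 | CC(C)=CCC/C(C)=C/C[C@@H]1C[C@](CO[Si](CC)(CC)CC)(CC=C(C)C)C(=O)C(CC=C(C)C)=C1C | intermediate
19 | trimethylsilyl enol ether of the ring A ketone (C1=C9, C8 gem-dimethyl, C5 bearing prenyl and CH2OSiEt3) | CC(C)=CCC/C(C)=C/C[C@@H]1C[C@](CO[Si](CC)(CC)CC)(CC=C(C)C)C(O[Si](C)(C)C)=C(CC=C(C)C)C1(C)C | intermediate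
20 | 3,4-dihydroxybenzaldehyde | O=Cc1ccc(O)c(O)c1 | starting material
21 | 3,4-bis(tert-butyldimethylsilyloxy)benzaldehyde | O=Cc1ccc(O[Si](C)(C)C(C)(C)C)c(O[Si](C)(C)C(C)(C)C)c1 | intermediate
22 | 4-(2,2-dibromoethenyl)-1,2-bis(tert-butyldimethylsilyloxy)benzene | BrC(Br)=Cc1ccc(O[Si](C)(C)C(C)(C)C)c(O[Si](C)(C)C(C)(C)C)c1 | intermediate
23 | lithium [3,4-bis(tert-butyldimethylsilyloxy)phenyl]acetylide (not isolated) | [Li+].[C-]#Cc1ccc(O[Si](C)(C)C(C)(C)C)c(O[Si](C)(C)C(C)(C)C)c1 | intermediate
24 | 3-[3,4-bis(tert-butyldimethylsilyloxy)phenyl]prop-2-ynal | O=CC#Cc1ccc(O[Si](C)(C)C(C)(C)C)c(O[Si](C)(C)C(C)(C)C)c1 | intermediate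
25 | lithium enolate of the ring A ketone (C1=C9; not isolated) | CC(C)=CCC/C(C)=C/C[C@@H]1C[C@](CO[Si](CC)(CC)CC)(CC=C(C)C)C([O-])=C(CC=C(C)C)C1(C)C.[Li+] | intermediate
26 | aldol adduct: ring A ketone, C1 bearing prenyl and CH(OH)C≡CAr, C5 bearing prenyl and CH2OSiEt3, C2 and C4 cis to each other and trans to geranyl (carbinol epimers) | CC(C)=CCC/C(C)=C/C[C@@H]1C[C@](CO[Si](CC)(CC)CC)(CC=C(C)C)C(=O)[C@@](CC=C(C)C)(C(O)C#Cc2ccc(O[Si](C)(C)C(C)(C)C)c(O[Si](C)(C)C(C)(C)C)c2)C1(C)C | intermediate
27 | diol: as 26 with free CH2OH on C5 | CC(C)=CCC/C(C)=C/C[C@@H]1C[C@](CO)(CC=C(C)C)C(=O)[C@@](CC=C(C)C)(C(O)C#Cc2ccc(O[Si](C)(C)C(C)(C)C)c(O[Si](C)(C)C(C)(C)C)c2)C1(C)C | intermediate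
28 | ring A ketone with formyl on C5 and 3-arylpropynoyl on C1 | CC(C)=CCC/C(C)=C/C[C@@H]1C[C@](C=O)(CC=C(C)C)C(=O)[C@@](CC=C(C)C)(C(=O)C#Cc2ccc(O[Si](C)(C)C(C)(C)C)c(O[Si](C)(C)C(C)(C)C)c2)C1(C)C | intermediate
29 | ring A ketone with (E)-aldoxime on C5 and 3-arylpropynoyl on C1 | CC(C)=CCC/C(C)=C/C[C@@H]1C[C@](/C=N/O)(CC=C(C)C)C(=O)[C@@](CC=C(C)C)(C(=O)C#Cc2ccc(O[Si](C)(C)C(C)(C)C)c(O[Si](C)(C)C(C)(C)C)c2)C1(C)C | intermediate
30 | nitrile oxide on C5 (not isolated) | CC(C)=CCC/C(C)=C/C[C@@H]1C[C@](C#[N+][O-])(CC=C(C)C)C(=O)[C@@](CC=C(C)C)(C(=O)C#Cc2ccc(O[Si](C)(C)C(C)(C)C)c(O[Si](C)(C)C(C)(C)C)c2)C1(C)C | intermediate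
31 | isoxazole-fused bicyclo[3.3.1]nonane-2,9-dione (isoxazole C–C bond = C3–C4, N on C4, aryl on the O-bearing carbon) | CC(C)=CCC/C(C)=C/C[C@@H]1C[C@]2(CC=C(C)C)C(=O)[C@@](CC=C(C)C)(C(=O)c3c2noc3-c2ccc(O[Si](C)(C)C(C)(C)C)c(O[Si](C)(C)C(C)(C)C)c2)C1(C)C | intermediate
32 | enaminone: C4 amino, C3 aroyl, C2 and C9 ketones (not isolated) | CC(C)=CCC/C(C)=C/C[C@@H]1C[C@]2(CC=C(C)C)C(=O)[C@@](CC=C(C)C)(C(=O)C(C(=O)c3ccc(O[Si](C)(C)C(C)(C)C)c(O[Si](C)(C)C(C)(C)C)c3)=C2N)C1(C)C | intermediate
33 | bis(tert-butyldimethylsilyl) oblongifolin B | CC(C)=CCC/C(C)=C/C[C@@H]1C[C@]2(CC=C(C)C)C(=O)[C@@](CC=C(C)C)(C(=O)C(C(=O)c3ccc(O[Si](C)(C)C(C)(C)C)c(O[Si](C)(C)C(C)(C)C)c3)=C2O)C1(C)C | intermediate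
34 | oblongifolin B (C4 enol tautomer drawn; 7R; prenyl groups on C1 and C5 and geranyl on C7 on the ring A face opposite to C2 and C4) | CC(C)=CCC/C(C)=C/C[C@@H]1C[C@]2(CC=C(C)C)C(=O)[C@@](CC=C(C)C)(C(=O)C(C(=O)c3ccc(O)c(O)c3)=C2O)C1(C)C | target

**Step count and risks**

Total step count: 21 (steps 1–11 and 15–21 on the main line, steps 12–14 for the aryl propynal).
Longest linear sequence: 18 steps (1–11, then 15–21).

Steps most likely to fail:

1. Step 15 (aldol union at C1). The enolate 25 is fully substituted at C1 and flanked by C8, so addition to 24 may be too slow, the lithium aldolate may revert by retro-aldol cleavage before the cold quench, or the facial selectivity at C1 may be low. Fallback (the C2–C3 bond is made by acetylide addition instead of the C1–C2 bond by an aldol with the ynal): starting from 19, the enolate 25 is generated as before and trapped with monomeric formaldehyde, the smallest aldehyde, to give the C1 hydroxymethyl ketone F1. Oxidation with Dess–Martin periodinane gives the α-quaternary keto aldehyde F2. The lithium acetylide 23, made from 22 with n-BuLi, is then added at −78 °C to the aldehyde; the C9 ketone lies between two quaternary carbons and should not compete. Cold protonation returns to the route at 26.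

2. Step 18 (oxime formation beside the ynone). Hydroxylamine may add in conjugate fashion to the ynone, in competition with condensation at the hindered aldehyde. Fallback (the alkyne is protected as a metal complex): starting from 28, Co2(CO)8 in CH2Cl2 at 23 °C converts the alkyne into its hexacarbonyldicobalt complex F3, which is no longer a Michael acceptor. Oxime formation under the conditions of step 18 gives the complexed oxime F4. Oxidative decomplexation with I2 in THF at 0 °C frees the alkyne and returns to the route at 29.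

3. Step 20 (N–O cleavage and hydrolysis). The enaminone 32 is stabilised by two acyl groups and may resist hydrolysis, while more forcing acid may add the enol oxygen to a prenyl alkene (cyclisation to a pyran). Fallback (activation at nitrogen instead of acid hydrolysis): starting from 31, the N–O bond is cleaved with Mo(CO)6 as before and 32 is isolated. Boc2O and DMAP in MeCN give the N-tert-butoxycarbonyl enaminone F5. LiOH in degassed THF–MeOH–H2O then displaces tert-butyl carbamate at C4 by addition–elimination and cleaves the aryl silyl ethers in the same operation, so that acidification returns to the route at the target 34.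

**Further compounds**

F1 | step 15 | ring A ketone with prenyl and CH2OH on C1 and prenyl and CH2OSiEt3 on C5 | CC(C)=CCC/C(C)=C/C[C@@H]1C[C@](CO[Si](CC)(CC)CC)(CC=C(C)C)C(=O)[C@@](CC=C(C)C)(CO)C1(C)C
F2 | step 15 | ring A ketone with prenyl and CHO on C1 and prenyl and CH2OSiEt3 on C5 | CC(C)=CCC/C(C)=C/C[C@@H]1C[C@](CO[Si](CC)(CC)CC)(CC=C(C)C)C(=O)[C@@](CC=C(C)C)(C=O)C1(C)C
F3 | step 18 | hexacarbonyldicobalt complex of the alkyne of 28 | CC(C)=CCC/C(C)=C/C[C@@H]1C[C@](C=O)(CC=C(C)C)C(=O)[C@@](CC=C(C)C)(C(=O)C23[Co]4(=C=O)(=C=O)(=C=O)[Co]2(=C=O)(=C=O)(=C=O)C34c2ccc(O[Si](C)(C)C(C)(C)C)c(O[Si](C)(C)C(C)(C)C)c2)C1(C)C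
F4 | step 18 | hexacarbonyldicobalt complex of the alkyne of 29 | CC(C)=CCC/C(C)=C/C[C@@H]1C[C@](/C=N/O)(CC=C(C)C)C(=O)[C@@](CC=C(C)C)(C(=O)C23[Co]4(=C=O)(=C=O)(=C=O)[Co]2(=C=O)(=C=O)(=C=O)C34c2ccc(O[Si](C)(C)C(C)(C)C)c(O[Si](C)(C)C(C)(C)C)c2)C1(C)C
F5 | step 20 | N-tert-butoxycarbonyl derivative of enaminone 32 | CC(C)=CCC/C(C)=C/C[C@@H]1C[C@]2(CC=C(C)C)C(=O)[C@@](CC=C(C)C)(C(=O)C(C(=O)c3ccc(O[Si](C)(C)C(C)(C)C)c(O[Si](C)(C)C(C)(C)C)c3)=C2NC(=O)OC(C)(C)C)C1(C)C
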